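**Plan**

1. Numbering used throughout: C1 (methacrylate carbinol), C2, C3 (isobutyrate carbinol), C4 (quaternary, CH3), C5, C6 (C=O), C7, C8 (=C–CH3), C9, C10, C11 (CMe2). Cyclobutane is C4–C5–C10–C9, cyclohexenone is C4–C5–C6–C7–C8–C9, ring A (seven-membered) is C1–C2–C3–C4–C5–C10–C11.
2. Retrosynthesis: the O1 ester and the C6 carbonyl are taken off, then C9–C10 is cut to a C10 ketone and an allylic C9 methylene. What is left is a cyclohexene C4–C5–C6–C7=C8(CH3)–C9 fused through C4–C5 to ring A with C5 next to the C10 carbonyl. That is the adduct of isoprene (C6 to C9) with a 3-methylcyclohept-2-enone (C4=C5–C10=O), so C4–C9 and C5–C6 are cut together.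
3. The cycloheptenone is cut at C4=C5 (metathesis), C5–C10 (vinyl addition), C1–H with the O3 ester (Tishchenko) and C2–C3 (aldol).
4. Forward: the chain C10–C11–C1–C2–C3–C4 is joined by an aldol reaction, ring A closes by metathesis, the six-membered ring by the Diels-Alder reaction, the four-membered ring by Norrish-Yang photocyclisation. Deoxygenation at C10, oxidation at C6 and acylation of O1 finish the route.
5. Stereochemistry: C3 comes from a reagent-controlled boron aldol and C1 from the 1,3-anti Evans-Tishchenko reduction, which also places the isobutyrate on O3. C4 and C5 come from suprafacial cycloaddition anti to the C3 ester, and C9 and C10 are dictated by the cage.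

Key step: step 9

Remark: 4-hydroxy-3,3-dimethylbutan-2-one is taken as a purchasable ketone.
Remark: the sense of induction of (−)-Ipc2BCl (R at C3, attack on the Re face of the enal) is assumed from its behaviour with methyl ketones and other enals. It would be confirmed by Mosher ester analysis of 5, and the antipodal reagent used if the assignment is reversed.
Remark: 11 and 12 are carried as mixtures of C10 epimers, which step 8 removes.

**Step 1**
Reactants: 1 4-hydroxy-3,3-dimethylbutan-2-one
Product: 2 3,3-dimethyl-4-(triethylsilyloxy)butan-2-one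
Conditions: TESCl, imidazole, CH2Cl2, 0 °C to rt
Reagents that add atoms: chlorotriethylsilane, CC[Si](Cl)(CC)CC
Why: Routine silylation of a primary alcohol, the triethylsilyl group being chosen because it survives steps 2 to 4 and can be oxidised off directly in step 5; no stereocenter is formed.

**Step 2**
Reactants: 2 3,3-dimethyl-4-(triethylsilyloxy)butan-2-one; 3 methacrolein
Product: 5 (R)-5-hydroxy-2,2,6-trimethyl-1-(triethylsilyloxy)hept-6-en-3-one, via boron enolate 4 (not isolated)
Conditions: (−)-Ipc2BCl, Et3N, Et2O, 0 °C; then 3, −78 to −20 °C; H2O2, pH 7 buffer, MeOH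
Reagents that add atoms: none
Why: Paterson boron aldol, in which the ketone can enolise only at its methyl group (the other α carbon is quaternary) and the isopinocampheyl ligands of the boron enolate should direct addition to the Re face of methacrolein through a cyclic transition state, setting C3 as R.

**Step 3**
Reactants: 5 (R)-5-hydroxy-2,2,6-trimethyl-1-(triethylsilyloxy)hept-6-en-3-one; 6 isobutyraldehyde
Product: 7 (3R,5R)-5-hydroxy-2,6,6-trimethyl-7-(triethylsilyloxy)hept-1-en-3-yl 2-methylpropanoate
Conditions: SmI2 (0.3 equiv), 6 (5 equiv), THF, −10 °C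
Reagents that add atoms: none
Why: Evans-Tishchenko reduction, in which the samarium-bound hemiacetal formed from the C3 alkoxide and isobutyraldehyde delivers hydride intramolecularly through a chair-like bicyclic transition state to the C1 ketone, setting C1 anti to C3 (R) and leaving the isobutyrate on O3 with O1 free.

**Step 4**
Reactants: 7 (3R,5R)-5-hydroxy-2,6,6-trimethyl-7-(triethylsilyloxy)hept-1-en-3-yl 2-methylpropanoate
Product: 8 (3R,5R)-5-(tert-butyldimethylsilyloxy)-2,6,6-trimethyl-7-(triethylsilyloxy)hept-1-en-3-yl 2-methylpropanoate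
Conditions: TBSOTf, 2,6-lutidine, CH2Cl2, −78 to 0 °C
Reagents that add atoms: tert-butyldimethylsilyl triflate, CC(C)(C)[Si](C)(C)OS(=O)(=O)C(F)(F)F
Why: Silyl triflate with a hindered base silylates the neopentyl secondary alcohol at low temperature before any 1,3-acyl migration can occur; no stereocenter is touched.

**Step 5**
Reactants: 8 (3R,5R)-5-(tert-butyldimethylsilyloxy)-2,6,6-trimethyl-7-(triethylsilyloxy)hept-1-en-3-yl 2-methylpropanoate
Product: 9 (3R,5R)-5-(tert-butyldimethylsilyloxy)-2,6,6-trimethyl-7-oxohept-1-en-3-yl 2-methylpropanoate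
Conditions: (COCl)2, DMSO, CH2Cl2, −78 to −30 °C; Et3N, −78 to 0 °C
Reagents that add atoms: none
Why: Swern oxidation run directly on the silyl ether, since activated DMSO cleaves primary triethylsilyl ethers and oxidises them in the same flask while the secondary TBS ether and the ester are untouched, giving a non-enolisable neopentyl aldehyde.

**Step 6**
Reactants: 9 (3R,5R)-5-(tert-butyldimethylsilyloxy)-2,6,6-trimethyl-7-oxohept-1-en-3-yl 2-methylpropanoate; 10 vinylmagnesium bromide
Product: 11 (3R,5R)-5-(tert-butyldimethylsilyloxy)-7-hydroxy-2,6,6-trimethylnona-1,8-dien-3-yl 2-methylpropanoate (both C7 epimers)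
Conditions: THF, −78 °C; aq. NH4Cl
Reagents that add atoms: none
Why: Grignard addition, the aldehyde being far more electrophilic than the hindered isobutyrate at −78 °C; the new carbinol centre (C10 of the target) forms as a mixture that step 8 erases.

**Step 7**
Reactants: 11 (3R,5R)-5-(tert-butyldimethylsilyloxy)-7-hydroxy-2,6,6-trimethylnona-1,8-dien-3-yl 2-methylpropanoate
Product: 12 (1R,6R)-6-(tert-butyldimethylsilyloxy)-4-hydroxy-2,5,5-trimethylcyclohept-2-en-1-yl 2-methylpropanoate (both C4 epimers)
Conditions: second-generation Grubbs catalyst (H2IMes)(PCy3)Cl2Ru=CHPh (5 mol%), CH2Cl2, 40 °C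
Reagents that add atoms: none
Why: Ring-closing metathesis, the catalyst loading on the monosubstituted vinyl group and closing onto the 1,1-disubstituted alkene, helped by the gem-dimethyl group, to give the trisubstituted C4=C5 alkene of ring A, whose geometry the ring fixes.

**Step 8**
Reactants: 12 (1R,6R)-6-(tert-butyldimethylsilyloxy)-4-hydroxy-2,5,5-trimethylcyclohept-2-en-1-yl 2-methylpropanoate
Product: 13 (1R,6R)-6-(tert-butyldimethylsilyloxy)-2,5,5-trimethyl-4-oxocyclohept-2-en-1-yl 2-methylpropanoate
Conditions: Dess-Martin periodinane, NaHCO3, CH2Cl2, rt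
Reagents that add atoms: none
Why: Dess-Martin oxidation of the allylic alcohol under buffered neutral conditions converges both epimers on the enone without disturbing the γ-acyloxy group.

**Step 9**
Reactants: 13 (1R,6R)-6-(tert-butyldimethylsilyloxy)-2,5,5-trimethyl-4-oxocyclohept-2-en-1-yl 2-methylpropanoate; 14 isoprene
Product: 15 cis-fused adduct, (1R,3R,4R,5S)-1-(tert-butyldimethylsilyloxy)-3-(isobutyryloxy)-4,8,11,11-tetramethylbicyclo[5.4.0]undec-7-en-10-one in the numbering of the plan (C4 methyl and C5 hydrogen cis, C4–C9 bond anti to O3)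
Conditions: EtAlCl2 (2.5 equiv), 14 (10 equiv), toluene/CH2Cl2, −40 to 0 °C; cold aqueous quench
Reagents that add atoms: none
Why: EtAlCl2 binds the C10 carbonyl and lowers the enone LUMO, and isoprene then adds in a concerted but asynchronous [4+2] cycloaddition in which bonding from the β carbon C4 to C9 runs ahead of C5–C6. The closest known reaction type is the aluminium-halide-promoted Diels-Alder reaction of 3-methylcycloalkenones with isoprene, which gives cis-fused bicycles carrying an angular methyl group. The cyclohexene C4–C5–C6–C7–C8–C9 closes by cycloaddition with both new bonds formed on one face of the ring alkene, so the C4 methyl and the C5 hydrogen end cis. The face is set by C3: allylic 1,2-strain with the C4 methyl should hold the isobutyrate pseudoaxial, where it shields its own face, while the trans C1 silyl ether then sits pseudoequatorial, so the diene should add anti to O3 and fix C4 as R and C5 as S. The step needs para regioselectivity and this facial selectivity; the first follows from the larger HOMO coefficient at the isoprene terminus next to its methyl (C9) pairing with C4, the second from the C3 stereocenter. A cold quench is needed so that C5, α to the ketone, does not epimerise to the trans-fused isomer, which cannot undergo step 10.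

**Step 10**
Reactants: 15 cis-fused Diels-Alder adduct
Product: 16 tricyclic cyclobutanol (C9–C10 bond formed, hydroxyl on C10 syn to the C6–C7–C8 bridge)
Conditions: hν (300 nm, Pyrex), degassed t-BuOH/benzene, 5 mM, rt
Reagents that add atoms: none
Why: Norrish-Yang photocyclisation, in which the n,π* excited C10 carbonyl abstracts the pseudoaxial allylic hydrogen on C9 through a six-membered transition state (open only to the cis-fused conformer with C10 and C9 gauche) and the 1,4-biradical closes C9–C10, the ketyl p orbital being held by ring A towards C9 and not C7, while the configurations at C9 and C10 are dictated by the cage because the C11 tether can only lie on the face away from the C6–C8 bridge.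

**Step 11**
Reactants: 16 tricyclic cyclobutanol
Product: 17 C10 methyl oxalate of 16
Conditions: ClC(O)CO2Me, DMAP, Et3N, CH2Cl2, 0 °C to rt
Reagents that add atoms: methyl chlorooxoacetate, COC(=O)C(Cl)=O
Why: Acylation with the highly electrophilic oxalyl half-ester chloride under DMAP catalysis works on hindered tertiary alcohols and avoids a free alkoxide, which could open the strained cyclobutanol by retro-allylation.

**Step 12**
Reactants: 17 C10 methyl oxalate
Product: 18 deoxygenated tricycle (C10–H, C7=C8 alkene, O1 silyl ether, O3 isobutyrate)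
Conditions: Bu3SnH (5 equiv), PhSeSePh (10 mol%), AIBN, toluene, 100 °C
Reagents that add atoms: none
Why: Tin hydride reduction of a tertiary methyl oxalate (the oxalate variant of the Barton-McCombie deoxygenation), in which the C10 radical is trapped by benzeneselenol generated in the flask before the cyclobutyl radical can open, and hydrogen can only arrive on the face syn to the C6–C8 bridge because C11 is tied back, which fixes C10 as in the target.

**Step 13**
Reactants: 18 deoxygenated tricycle
Product: 19 tricyclic enone (C6 ketone conjugated with C7=C8)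
Conditions: CrO3, 3,5-dimethylpyrazole, CH2Cl2, −20 °C
Reagents that add atoms: chromium trioxide, O=[Cr](=O)=O
Why: Allylic oxidation of the kind that converts α-pinene into verbenone, C6 being the only allylic methylene that is not a bridgehead, so that the conjugated enone should form without touching a stereocenter.

**Step 14**
Reactants: 19 tricyclic enone
Product: 20 C1 alcohol
Conditions: HF·pyridine, THF, 0 °C to rt
Reagents that add atoms: none
Why: Fluoride desilylation under mildly acidic conditions frees the C1 hydroxyl without base, so that neither acyl migration from O3 nor damage to the enone is expected.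

**Step 15**
Reactants: 20 C1 alcohol; 21 methacrylic anhydride
Product: 22 CNP0214356.1, (1R,3R,4R,5R,9R,10S) in the numbering of the plan
Conditions: Et3N, DMAP, BHT (trace), CH2Cl2, rt to 40 °C
Reagents that add atoms: none
Why: DMAP-catalysed acylation of the hindered secondary alcohol with the anhydride, with a radical inhibitor against polymerisation of the methacrylate; the C1 configuration is retained.

**Compound list**

1 | 4-hydroxy-3,3-dimethylbutan-2-one | CC(=O)C(C)(C)CO | starting material
2 | 3,3-dimethyl-4-(triethylsilyloxy)butan-2-one | CC(=O)C(C)(C)CO[Si](CC)(CC)CC | intermediate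
3 | methacrolein | C=C(C)C=O | starting material
4 | diisopinocampheylboron enolate of 2 | C=C(OB([C@@H]1C[C@@H]2C[C@H]([C@H]1C)C2(C)C)[C@@H]1C[C@@H]2C[C@H]([C@H]1C)C2(C)C)C(C)(C)CO[Si](CC)(CC)CC | intermediate
5 | (R)-5-hydroxy-2,2,6-trimethyl-1-(triethylsilyloxy)hept-6-en-3-one | C=C(C)[C@H](O)CC(=O)C(C)(C)CO[Si](CC)(CC)CC | intermediate
6 | isobutyraldehyde | CC(C)C=O | starting material
7 | (3R,5R)-5-hydroxy-2,6,6-trimethyl-7-(triethylsilyloxy)hept-1-en-3-yl 2-methylpropanoate | C=C(C)[C@H](OC(=O)C(C)C)C[C@@H](O)C(C)(C)CO[Si](CC)(CC)CC | intermediate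
8 | (3R,5R)-5-(tert-butyldimethylsilyloxy)-2,6,6-trimethyl-7-(triethylsilyloxy)hept-1-en-3-yl 2-methylpropanoate | C=C(C)[C@H](OC(=O)C(C)C)C[C@@H](O[Si](C)(C)C(C)(C)C)C(C)(C)CO[Si](CC)(CC)CC | intermediate
9 | (3R,5R)-5-(tert-butyldimethylsilyloxy)-2,6,6-trimethyl-7-oxohept-1-en-3-yl 2-methylpropanoate | C=C(C)[C@H](OC(=O)C(C)C)C[C@@H](O[Si](C)(C)C(C)(C)C)C(C)(C)C=O | intermediate
10 | vinylmagnesium bromide | C=C[Mg]Br | starting material
11 | (3R,5R)-5-(tert-butyldimethylsilyloxy)-7-hydroxy-2,6,6-trimethylnona-1,8-dien-3-yl 2-methylpropanoate, both C7 epimers | C=C(C)[C@H](OC(=O)C(C)C)C[C@@H](O[Si](C)(C)C(C)(C)C)C(C)(C)C(O)C=C | intermediate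
12 | (1R,6R)-6-(tert-butyldimethylsilyloxy)-4-hydroxy-2,5,5-trimethylcyclohept-2-en-1-yl 2-methylpropanoate, both C4 epimers | OC1C=C(C)[C@H](OC(=O)C(C)C)C[C@@H](O[Si](C)(C)C(C)(C)C)C1(C)C | intermediate
13 | (1R,6R)-6-(tert-butyldimethylsilyloxy)-2,5,5-trimethyl-4-oxocyclohept-2-en-1-yl 2-methylpropanoate | O=C1C=C(C)[C@H](OC(=O)C(C)C)C[C@@H](O[Si](C)(C)C(C)(C)C)C1(C)C | intermediate
14 | isoprene | C=CC(C)=C | starting material
15 | cis-fused Diels-Alder adduct, C10 ketone, C7=C8 alkene, O1 TBS, O3 isobutyrate | CC(C)(C)[Si](C)(C)O[C@@H]1C[C@@H](OC(=O)C(C)C)[C@@]2(C)[C@H](CC=C(C)C2)C(=O)C1(C)C | intermediate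
16 | tricyclic cyclobutanol, C10–OH syn to the C6–C8 bridge | CC(C)(C)[Si](C)(C)O[C@@H]1C[C@@H](OC(=O)C(C)C)[C@@]2(C)[C@@H]3CC=C(C)[C@H]2[C@]3(O)C1(C)C | intermediate
17 | C10 methyl oxalate of 16 | CC(C)(C)[Si](C)(C)O[C@@H]1C[C@@H](OC(=O)C(C)C)[C@@]2(C)[C@@H]3CC=C(C)[C@H]2[C@]3(OC(=O)C(=O)OC)C1(C)C | intermediate
18 | deoxygenated tricycle, C10–H | CC(C)(C)[Si](C)(C)O[C@@H]1C[C@@H](OC(=O)C(C)C)[C@@]2(C)[C@@H]3CC=C(C)[C@H]2[C@@H]3C1(C)C | intermediate
19 | tricyclic enone, C6 ketone, O1 TBS | CC(C)(C)[Si](C)(C)O[C@@H]1C[C@@H](OC(=O)C(C)C)[C@@]2(C)[C@@H]3C(=O)C=C(C)[C@H]2[C@@H]3C1(C)C | intermediate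
20 | C1 alcohol of the tricyclic enone | O[C@@H]1C[C@@H](OC(=O)C(C)C)[C@@]2(C)[C@@H]3C(=O)C=C(C)[C@H]2[C@@H]3C1(C)C | intermediate
21 | methacrylic anhydride | C=C(C)C(=O)OC(=O)C(C)=C | starting material
22 | CNP0214356.1 | C=C(C)C(=O)O[C@@H]1C[C@@H](OC(=O)C(C)C)[C@@]2(C)[C@@H]3C(=O)C=C(C)[C@H]2[C@@H]3C1(C)C | target

**Step count and risks**

Total steps: 15. Longest linear sequence: 15 steps (1 to 22).

Step 10 (Norrish-Yang photocyclisation). α-Cleavage of the excited ketone at C10–C11, quenching of the excited carbonyl by the nearby C7=C8 alkene, or fragmentation of the 1,4-biradical across C4–C5 may outrun closure of the four-membered ring. The fallback makes the same bond in the ground state and sets out from 15. Allylic hydroxylation with SeO2 (cat.) and t-BuOOH in CH2Cl2, which attacks the ring methylene at the more substituted end of the alkene, should give the C9 allylic alcohol F3. Ph3P with hexachloroacetone in CH2Cl2 at 0 °C should convert it into the C9 allylic chloride F4. SmI2 in THF/HMPA at −78 °C then brings about an intramolecular Barbier allylation of the C10 ketone, for which the carbonyl π* orbital is again directed at C9. This returns to the route at 16.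

Step 9 (Diels-Alder). The hindered β,β-disubstituted enone may react so slowly that Lewis-acid-induced polymerisation of isoprene takes over. The fallback uses a more nucleophilic diene and sets out from 13. 2-(tert-Butyldimethylsilyloxy)buta-1,3-diene with Me2AlCl in CH2Cl2 at −40 °C should give, with the same regiochemistry and the same facial preference, the silyl enol ether adduct F1. CsF and PhNTf2 in DME convert the enol ether regiospecifically into the C8 enol triflate F2. Negishi coupling with MeZnCl and Pd(PPh3)4 in THF installs the C8 methyl. This returns to the route at 15.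

Step 12 (radical deoxygenation). Thermal fragmentation of the hindered oxalate may be slow, and the C10 cyclobutyl radical may open by scission of the allylic C4–C9 bond before it is reduced. The fallback is a Markó-Lam deoxygenation at room temperature and sets out from 16. 4-Methylbenzoyl chloride with DMAP in pyridine at 60 °C gives the C10 toluate F5. SmI2 with HMPA in THF at rt cleaves it by single-electron transfer and reduces the tertiary radical on to the organosamarium, which is protonated. This returns to the route at 18.

**Further compounds**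

F1 | step 9 | silyl enol ether adduct, C8–OTBS in place of the C8 methyl of 15 | CC(C)(C)[Si](C)(C)O[C@@H]1C[C@@H](OC(=O)C(C)C)[C@@]2(C)[C@H](CC=C(O[Si](C)(C)C(C)(C)C)C2)C(=O)C1(C)C
F2 | step 9 | C8 enol triflate | CC(C)(C)[Si](C)(C)O[C@@H]1C[C@@H](OC(=O)C(C)C)[C@@]2(C)[C@H](CC=C(OS(=O)(=O)C(F)(F)F)C2)C(=O)C1(C)C
F3 | step 10 | C9 allylic alcohol of 15 | CC(C)(C)[Si](C)(C)O[C@@H]1C[C@@H](OC(=O)C(C)C)[C@@]2(C)[C@H](CC=C(C)C2O)C(=O)C1(C)C
F4 | step 10 | C9 allylic chloride of 15 | CC(C)(C)[Si](C)(C)O[C@@H]1C[C@@H](OC(=O)C(C)C)[C@@]2(C)[C@H](CC=C(C)C2Cl)C(=O)C1(C)C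
F5 | step 12 | C10 4-methylbenzoate of 16 | CC(C)(C)[Si](C)(C)O[C@@H]1C[C@@H](OC(=O)C(C)C)[C@@]2(C)[C@@H]3CC=C(C)[C@H]2[C@]3(OC(=O)c4ccc(C)cc4)C1(C)C
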